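**Retrosynthetic overview**

- Feature: in the seven-membered ring the arc C7–C8(CH3)–C9–C10 is an intact isoprene unit, held between the oxygen-bearing C6 and the quaternary ring-fusion carbon C1 of the cyclopentane ring.
- Key disconnection (formal [4+3]): C6–C7 and C1–C10. Target ⇒ hydroazulene dienol ether 15 ⇒ cyclopentenyl methoxycarbene chromium complex 12 + isoprene 13, by cyclopropanation (C6–C7, temporary C6–C8) and Cope rearrangement. The five-membered ring is made first, the seven-membered ring second.
- Carbene 12 ⇐ silylene-bridged bromocyclopentene 8 ⇐ (R)-4-silyloxycyclopentenone 1 (methyl by cuprate addition and Saegusa–Ito oxidation, then bromide, then isopropyl by 1,2-addition anti to the silyloxy group). The 2β,4β-silylene bridge steers C10 to the α face of C1.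
- After ring closure: enol ether → C6 dioxolane (sets H5); C2 inverted by oxidation and 4β-OH-directed reduction, then acetate; C6 ketone reduced from the α face and esterified with inversion (Mitsunobu) by O-benzylvanillic acid; α-epoxidation; hydrogenolysis.

Key step: step 8

Remark: daucane numbering is used for all intermediates. The skeleton is a hydroazulene with the five-membered ring C1–C5 and the seven-membered ring C1, C5–C10; C1 (ring fusion) and C8 carry methyl, C4 carries isopropyl, and C2, C4 and C6 carry oxygen. α is the face of H5; β is the face of the C1 methyl and the 4-oxygen. (R)-4-(tert-Butyldimethylsilyloxy)cyclopent-2-en-1-one and 4-(benzyloxy)-3-methoxybenzoic acid are taken as commercial. Hydride reagents are expected to reach C6 only from the α face, so the 6α-ester is planned with inversion and not by a directed reduction.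

**Route**

Step 1
Reactants: 1 (R)-4-(tert-butyldimethylsilyloxy)cyclopent-2-en-1-one
Product: 2 (3R,4R)-4-(tert-butyldimethylsilyloxy)-3-methyl-1-(trimethylsilyloxy)cyclopent-1-ene
Conditions: Me2CuLi (MeLi, CuI), TMSCl, THF, −78 °C; Et3N
Reagents that add atoms: lithium dimethylcuprate [Li+].C[Cu-]C; chlorotrimethylsilane C[Si](C)(C)Cl
Why: Cuprate conjugate addition should occur anti to the silyloxy group, and the enolate is silylated in the flask before it can expel the β-silyloxy group, which places the methyl on the future C1 and fixes the enol ether position for step 2.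

Step 2
Reactants: 2 (3R,4R)-4-(tert-butyldimethylsilyloxy)-3-methyl-1-(trimethylsilyloxy)cyclopent-1-ene
Product: 3 (R)-4-(tert-butyldimethylsilyloxy)-3-methylcyclopent-2-en-1-one
Conditions: Pd(OAc)2 (1.05 equiv), MeCN, rt
Reagents that add atoms: none
Why: Saegusa–Ito oxidation, in which the palladium enolate loses the only β-hydrogen (on the methyl-bearing carbon), restores the enone with the 3-methyl group and leaves the silyloxy stereocentre untouched.

Step 3
Reactants: 3 (R)-4-(tert-butyldimethylsilyloxy)-3-methylcyclopent-2-en-1-one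
Product: 5 (R)-2-bromo-4-(tert-butyldimethylsilyloxy)-3-methylcyclopent-2-en-1-one, via 2,3-dibromo ketone 4 (not isolated)
Conditions: Br2, CH2Cl2, −78 → 0 °C; then Et3N, 0 °C → rt
Reagents that add atoms: bromine BrBr
Why: Bromine addition to the enone followed by base-induced loss of HBr (acidic α-hydrogen, β-bromide; addition–elimination) is the standard entry to 2-bromo-3-methylcyclopentenones and makes the future C5 a vinyl bromide.

Step 4
Reactants: 5 (R)-2-bromo-4-(tert-butyldimethylsilyloxy)-3-methylcyclopent-2-en-1-one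
Product: 6 (1R,4R)-2-bromo-4-(tert-butyldimethylsilyloxy)-3-methyl-1-(propan-2-yl)cyclopent-2-en-1-ol (OH cis to the silyloxy group)
Conditions: i-PrMgCl, CeCl3 (anhydrous), THF, −78 °C; aq NH4Cl
Reagents that add atoms: isopropylmagnesium chloride CC(C)[Mg]Cl
Why: 1,2-Addition of the organocerium reagent (which suppresses enolisation, β-hydride reduction and bromine–magnesium exchange) should occur on the face of the flat ring anti to the silyloxy group, which sets C4 with its hydroxyl cis to the C2 oxygen (1,3-induction).

Step 5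
Reactants: 6 (1R,4R)-2-bromo-4-(tert-butyldimethylsilyloxy)-3-methyl-1-(propan-2-yl)cyclopent-2-en-1-ol
Product: 7 (1R,4R)-2-bromo-3-methyl-1-(propan-2-yl)cyclopent-2-ene-1,4-diol (cis-diol)
Conditions: Bu4NF, THF, 0 °C → rt
Reagents that add atoms: none
Why: Fluoride cleavage of the secondary silyl ether frees the cis-1,3-diol without touching the vinyl bromide or the tertiary alcohol.

Step 6
Reactants: 7 (1R,4R)-2-bromo-3-methyl-1-(propan-2-yl)cyclopent-2-ene-1,4-diol
Product: 8 7-bromo-3,3-di-tert-butyl-6-methyl-1-(propan-2-yl)-2,4-dioxa-3-silabicyclo[3.2.1]oct-6-ene (2β,4β-O,O-silylene-bridged bromocyclopentene)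
Conditions: t-Bu2Si(OTf)2, 2,6-lutidine, CH2Cl2, 0 °C → rt
Reagents that add atoms: di-tert-butylsilyl bis(trifluoromethanesulfonate) CC(C)(C)[Si](OS(=O)(=O)C(F)(F)F)(OS(=O)(=O)C(F)(F)F)C(C)(C)C
Why: Cyclic silylene formation is possible only for the cis-1,3-diol (as with cyclic boronates of other cis-cyclopentane-1,3-diols), so it also rejects any trans isomer from step 4 and gives the bicycle whose O–Si–O bridge covers the β face of the cyclopentene.

Step 7
Reactants: 8 silylene-bridged bromocyclopentene; 9 chromium hexacarbonyl, Cr(CO)6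
Product: 12 pentacarbonyl[methoxy(silylene-bridged cyclopentenyl)carbene]chromium, via vinyllithium 10 (not isolated), via lithium acylchromate 11 (not isolated)
Conditions: t-BuLi (2.1 equiv), THF, −78 °C; Cr(CO)6, −78 °C → rt; then Me3OBF4, CH2Cl2, 0 °C
Reagents that add atoms: trimethyloxonium tetrafluoroborate C[O+](C)C.F[B-](F)(F)F
Why: Classical Fischer carbene synthesis, in which bromine–lithium exchange gives a vinyllithium that cannot β-eliminate in the five-membered ring, this adds to a CO ligand of Cr(CO)6, and the acylchromate is O-methylated by the oxonium salt.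

Step 8
Reactants: 12 pentacarbonyl[methoxy(silylene-bridged cyclopentenyl)carbene]chromium; 13 isoprene
Product: 15 2β,4β-(di-tert-butylsilylenedioxy)-6-methoxydauca-5,8-diene, via cis-divinylcyclopropane 14 (not isolated)
Conditions: isoprene (20 equiv), BHT (cat.), toluene, sealed tube, 90 → 110 °C
Reagents that add atoms: none
Why: Thermal loss of CO from the zerovalent chromium carbene lets isoprene coordinate, and a chromacyclobutane collapses by reductive elimination to the methoxy-substituted vinylcyclopropane 14 (C6–C7 and C6–C8 formed); the closest known reaction type is the tandem cyclopropanation/Cope rearrangement (formal [4+3] cycloaddition) of alkenyl Fischer carbene complexes with 1,3-dienes. The seven-membered ring closes by the boat-shaped [3,3]-sigmatropic shift of the cis-divinylcyclopropane (C1–C10 formed, C6–C8 broken, driven by release of ring strain), and trans isomers can reach the cis form by reversible homolysis of the donor- and vinyl-stabilised C6–C8 bond. The only new stereocentre, quaternary C1, is set by the face of the cyclopentene that C10 reaches: the di-tert-butylsilylene bridge covers the β face, so C10 should bond on the α (exo) face and the methyl ends up β. The step needs cyclopropanation of the 1,1-disubstituted double bond of isoprene, which the electrophilic carbene carbon should prefer because bonding to the CH2 terminus next to the methyl-bearing carbon develops positive charge at a tertiary allylic position. The tetrasubstituted alkene of 12 is too hindered to act as a Diels–Alder dienophile, which removes the usual competing pathway.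

Step 9
Reactants: 15 2β,4β-(di-tert-butylsilylenedioxy)-6-methoxydauca-5,8-diene
Product: 16 2β,4β-(di-tert-butylsilylenedioxy)-6,6-(ethylenedioxy)dauc-8-ene (H5 α)
Conditions: HOCH2CH2OH (10 equiv), PPTS (10 mol %), CH2Cl2, 0 °C → rt
Reagents that add atoms: ethylene glycol OCCO
Why: Acid-catalysed transketalisation of the enol ether, in which C5 should be protonated on the α face (anti to the silylene bridge and the C1 methyl) and the oxocarbenium ion is trapped by the diol with loss of methanol, sets H5 and masks C6, while the C4 oxygen, still a silyl ether, is a poor leaving group and should not ionise.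

Step 10
Reactants: 16 2β,4β-(di-tert-butylsilylenedioxy)-6,6-(ethylenedioxy)dauc-8-ene
Product: 17 6,6-(ethylenedioxy)dauc-8-ene-2β,4β-diol
Conditions: HF·pyridine, pyridine, THF, 0 °C → rt
Reagents that add atoms: none
Why: Fluoride cleavage of both Si–O bonds of the silylene frees the 2β,4β-diol; with the enol ether gone the tertiary 4-hydroxyl is no longer prone to ionisation, and the dioxolane and the alkene are inert to the buffered reagent.

Step 11
Reactants: 17 6,6-(ethylenedioxy)dauc-8-ene-2β,4β-diol
Product: 18 6,6-(ethylenedioxy)-4β-hydroxydauc-8-en-2-one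
Conditions: Dess–Martin periodinane, pyridine, CH2Cl2, 0 °C → rt
Reagents that add atoms: none
Why: Dess–Martin oxidation converts the only secondary alcohol into the C2 ketone under buffered conditions, the tertiary 4β-hydroxyl being inert.

Step 12
Reactants: 18 6,6-(ethylenedioxy)-4β-hydroxydauc-8-en-2-one
Product: 19 6,6-(ethylenedioxy)dauc-8-ene-2α,4β-diol
Conditions: Me4NBH(OAc)3, MeCN/AcOH (1:1), −30 → 0 °C
Reagents that add atoms: none
Why: Hydroxyl-directed reduction, in which the 4β-hydroxyl exchanges onto boron and delivers hydride across the five-membered ring to the β face of the C2 carbonyl (the reagent reduces unassisted ketones only slowly), should give the 2α-alcohol anti to the 4β-hydroxyl.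

Step 13
Reactants: 19 6,6-(ethylenedioxy)dauc-8-ene-2α,4β-diol
Product: 20 2α-acetoxy-6,6-(ethylenedioxy)dauc-8-en-4β-ol
Conditions: Ac2O, pyridine, DMAP (cat.), CH2Cl2, rt
Reagents that add atoms: acetic anhydride CC(=O)OC(C)=O
Why: DMAP-catalysed acetylation takes the secondary 2α-hydroxyl and leaves the hindered tertiary 4β-hydroxyl free.

Step 14
Reactants: 20 2α-acetoxy-6,6-(ethylenedioxy)dauc-8-en-4β-ol
Product: 21 2α-acetoxy-4β-hydroxydauc-8-en-6-one (H5 α, trans-fused)
Conditions: PPTS, acetone/H2O (5:1), 55 °C
Reagents that add atoms: water O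
Why: Mild acid-catalysed ketal hydrolysis releases the C6 ketone, and H5 should stay (or equilibrate to) α because the trans-fused ketone, with C6 cis to the 4β-hydroxyl (hydrogen bond) and not to the isopropyl group, is expected to be the more stable epimer.

Step 15
Reactants: 21 2α-acetoxy-4β-hydroxydauc-8-en-6-one
Product: 22 2α-acetoxydauc-8-ene-4β,6β-diol
Conditions: NaBH4, MeOH, −20 → 0 °C
Reagents that add atoms: none
Why: Borohydride reduction should occur from the α face because the β face of the C6 carbonyl is covered by the cis-vicinal C1 methyl group, which gives the 6β-alcohol, the epimer needed for an esterification with inversion.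

Step 16
Reactants: 22 2α-acetoxydauc-8-ene-4β,6β-diol; 23 4-(benzyloxy)-3-methoxybenzoic acid
Product: 24 2α-acetoxy-4β-hydroxydauc-8-en-6α-yl 4-(benzyloxy)-3-methoxybenzoate
Conditions: PPh3, DIAD, toluene, 0 °C → rt
Reagents that add atoms: none
Why: Mitsunobu esterification, in which the 6β-hydroxyl is activated as the oxyphosphonium ion and displaced by the carboxylate from the open α face with inversion, installs the aroyl group with the 6α configuration while the tertiary 4β-hydroxyl is not activated.

Step 17
Reactants: 24 2α-acetoxy-4β-hydroxydauc-8-en-6α-yl 4-(benzyloxy)-3-methoxybenzoate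
Product: 25 2α-acetoxy-8α,9α-epoxy-4β-hydroxydaucan-6α-yl 4-(benzyloxy)-3-methoxybenzoate
Conditions: mCPBA, NaHCO3, CH2Cl2, 0 °C
Reagents that add atoms: 3-chloroperoxybenzoic acid OOC(=O)c1cccc(Cl)c1
Why: Peracid epoxidation (Prilezhaev reaction) of the only alkene should occur on the α face because the axial C1 methyl shields the β face of C8=C9 while the 6α-ester is pseudo-equatorial, and the bicarbonate buffer guards against transannular opening of the epoxide by the 4β-hydroxyl.

Step 18
Reactants: 25 2α-acetoxy-8α,9α-epoxy-4β-hydroxydaucan-6α-yl 4-(benzyloxy)-3-methoxybenzoate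
Product: 26 CNP0241679.3, 2α-acetoxy-8α,9α-epoxy-4β-hydroxydaucan-6α-yl 4-hydroxy-3-methoxybenzoate
Conditions: H2 (1 atm), Pd/C, EtOAc, rt
Reagents that add atoms: none
Why: Hydrogenolysis of the benzyl aryl ether under neutral conditions frees the phenol; no alkene remains, and the trisubstituted epoxide, both esters and the tertiary alcohol should be unaffected.

**Compound list**

1 | (R)-4-(tert-butyldimethylsilyloxy)cyclopent-2-en-1-one | O=C1C=C[C@H](O[Si](C)(C)C(C)(C)C)C1 | starting material
2 | (3R,4R)-4-(tert-butyldimethylsilyloxy)-3-methyl-1-(trimethylsilyloxy)cyclopent-1-ene (methyl trans to the silyloxy group) | C[Si](C)(C)OC1=C[C@@H](C)[C@H](O[Si](C)(C)C(C)(C)C)C1 | intermediate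
3 | (R)-4-(tert-butyldimethylsilyloxy)-3-methylcyclopent-2-en-1-one | O=C1C=C(C)[C@H](O[Si](C)(C)C(C)(C)C)C1 | intermediate
4 | (4R)-2,3-dibromo-4-(tert-butyldimethylsilyloxy)-3-methylcyclopentan-1-one (mixture at C2 and C3, formed in the flask) | O=C1C(Br)C(C)(Br)[C@H](O[Si](C)(C)C(C)(C)C)C1 | intermediate
5 | (R)-2-bromo-4-(tert-butyldimethylsilyloxy)-3-methylcyclopent-2-en-1-one | O=C1C(Br)=C(C)[C@H](O[Si](C)(C)C(C)(C)C)C1 | intermediate
6 | (1R,4R)-2-bromo-4-(tert-butyldimethylsilyloxy)-3-methyl-1-(propan-2-yl)cyclopent-2-en-1-ol | BrC1=C(C)[C@H](O[Si](C)(C)C(C)(C)C)C[C@@]1(O)C(C)C | intermediate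
7 | (1R,4R)-2-bromo-3-methyl-1-(propan-2-yl)cyclopent-2-ene-1,4-diol (cis-diol) | BrC1=C(C)[C@H](O)C[C@@]1(O)C(C)C | intermediate
8 | 7-bromo-3,3-di-tert-butyl-6-methyl-1-(propan-2-yl)-2,4-dioxa-3-silabicyclo[3.2.1]oct-6-ene (silylene bridge between the 2β and 4β oxygens) | BrC1=C(C)[C@H]2C[C@@]1(O[Si](C(C)(C)C)(C(C)(C)C)O2)C(C)C | intermediate
9 | chromium hexacarbonyl, Cr(CO)6 | O=C=[Cr](=C=O)(=C=O)(=C=O)(=C=O)=C=O | starting material
10 | vinyllithium from 8 (lithium on C5, formed in the flask) | [Li]C1=C(C)[C@H]2C[C@@]1(O[Si](C(C)(C)C)(C(C)(C)C)O2)C(C)C | intermediate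
11 | lithium pentacarbonyl(acyl)chromate from 10 (formed in the flask) | [Li+].[O-]C(=[Cr](=C=O)(=C=O)(=C=O)(=C=O)=C=O)C1=C(C)[C@H]2C[C@@]1(O[Si](C(C)(C)C)(C(C)(C)C)O2)C(C)C | intermediate
12 | pentacarbonyl[methoxy(3,3-di-tert-butyl-6-methyl-1-isopropyl-2,4-dioxa-3-silabicyclo[3.2.1]oct-6-en-7-yl)carbene]chromium | COC(=[Cr](=C=O)(=C=O)(=C=O)(=C=O)=C=O)C1=C(C)[C@H]2C[C@@]1(O[Si](C(C)(C)C)(C(C)(C)C)O2)C(C)C | intermediate
13 | isoprene | C=CC(C)=C | starting material
14 | 1-methoxy-2-methyl-2-vinyl-1-(silylene-bridged cyclopentenyl)cyclopropane, cis isomer (vinyl cis to cyclopentenyl; the diastereomer that rearranges on the α face; formed in the flask) | CO[C@@]1(C2=C(C)[C@H]3C[C@@]2(O[Si](C(C)(C)C)(C(C)(C)C)O3)C(C)C)C[C@]1(C)C=C | intermediate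
15 | 2β,4β-(di-tert-butylsilylenedioxy)-6-methoxydauca-5,8-diene | COC=2CC(C)=CC[C@@]3(C)[C@H]4C[C@@](O[Si](C(C)(C)C)(C(C)(C)C)O4)(C(C)C)C=23 | intermediate
16 | 2β,4β-(di-tert-butylsilylenedioxy)-6,6-(ethylenedioxy)dauc-8-ene (H5 α) | O1CCOC12CC(C)=CC[C@@]3(C)[C@H]4C[C@@](O[Si](C(C)(C)C)(C(C)(C)C)O4)(C(C)C)[C@H]23 | intermediate
17 | 6,6-(ethylenedioxy)dauc-8-ene-2β,4β-diol | O1CCOC12CC(C)=CC[C@@]3(C)[C@H](O)C[C@@](O)(C(C)C)[C@H]23 | intermediate
18 | 6,6-(ethylenedioxy)-4β-hydroxydauc-8-en-2-one | O1CCOC12CC(C)=CC[C@@]3(C)C(=O)C[C@@](O)(C(C)C)[C@H]23 | intermediate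
19 | 6,6-(ethylenedioxy)dauc-8-ene-2α,4β-diol | O1CCOC12CC(C)=CC[C@@]3(C)[C@@H](O)C[C@@](O)(C(C)C)[C@H]23 | intermediate
20 | 2α-acetoxy-6,6-(ethylenedioxy)dauc-8-en-4β-ol | O1CCOC12CC(C)=CC[C@@]3(C)[C@@H](OC(C)=O)C[C@@](O)(C(C)C)[C@H]23 | intermediate
21 | 2α-acetoxy-4β-hydroxydauc-8-en-6-one | O=C1CC(C)=CC[C@@]2(C)[C@@H](OC(C)=O)C[C@@](O)(C(C)C)[C@H]12 | intermediate
22 | 2α-acetoxydauc-8-ene-4β,6β-diol | O[C@@H]1CC(C)=CC[C@@]2(C)[C@@H](OC(C)=O)C[C@@](O)(C(C)C)[C@H]12 | intermediate
23 | 4-(benzyloxy)-3-methoxybenzoic acid (O-benzylvanillic acid) | COc1cc(C(=O)O)ccc1OCc1ccccc1 | starting material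
24 | 2α-acetoxy-4β-hydroxydauc-8-en-6α-yl 4-(benzyloxy)-3-methoxybenzoate | COc1cc(C(=O)O[C@H]2CC(C)=CC[C@@]3(C)[C@@H](OC(C)=O)C[C@@](O)(C(C)C)[C@H]23)ccc1OCc1ccccc1 | intermediate
25 | 2α-acetoxy-8α,9α-epoxy-4β-hydroxydaucan-6α-yl 4-(benzyloxy)-3-methoxybenzoate | COc1cc(C(=O)O[C@H]2C[C@@]3(C)O[C@H]3C[C@@]3(C)[C@@H](OC(C)=O)C[C@@](O)(C(C)C)[C@H]23)ccc1OCc1ccccc1 | intermediate
26 | CNP0241679.3, 2α-acetoxy-8α,9α-epoxy-4β-hydroxydaucan-6α-yl 4-hydroxy-3-methoxybenzoate | COc1cc(C(=O)O[C@H]2C[C@@]3(C)O[C@H]3C[C@@]3(C)[C@@H](OC(C)=O)C[C@@](O)(C(C)C)[C@H]23)ccc1O | target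

**Step count**

Total: 18 steps. Longest linear sequence: 18 steps (1 → 26); chromium hexacarbonyl, isoprene and the benzoic acid 23 enter as purchased materials.

**Steps most likely to fail**

Step 8. What may go wrong: carbene transfer to the unsubstituted vinyl group of isoprene (which would put the methyl on C9), or no transfer at all from the hindered tetrasubstituted complex. Fallback: the regiochemistry is fixed by using an alkene with a single double bond and building the second vinyl group afterwards. Carbene 12 is heated with methyl methacrylate; cyclopropanation of α,β-unsaturated esters by Fischer carbene complexes is long-established chemistry, and it can only join C6 to the CH2 carbon and to the methyl-bearing carbon. This should give methyl 2-methoxy-1-methyl-2-(silylene-bridged cyclopentenyl)cyclopropane-1-carboxylate F1. Reduction with i-Bu2AlH at −78 °C should give the corresponding cyclopropanecarbaldehyde F2, and Wittig methylenation with Ph3P=CH2 then gives divinylcyclopropane 14, which rearranges on warming and so returns to the route at 15.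

Step 9. What may go wrong: acid ionises the C4–O bond that is allylic to the enol ether (loss of the bridge oxygen and formation of a 4,5-unsaturated C6 ketone), or the proton is delivered to the β face of C5. Fallback: the enol ether is removed without acid before any acid is used. From 15, bromoetherification with NBS and ethylene glycol (NaHCO3, MeCN, −20 °C) should give the 5-bromo-6-(2-hydroxyethoxy)-6-methoxy ketal F3. Bu3SnH with AIBN in toluene at 80 °C then removes the bromine, the C5 radical taking hydrogen from the α face, to give the 6-(2-hydroxyethoxy)-6-methoxy mixed ketal F4. With the enol ether gone, PPTS closes the dioxolane with loss of methanol, and the sequence returns to the route at 16.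

Step 16. What may go wrong: the hindered 6β-hydroxyl is not converted into the oxyphosphonium ion, or this intermediate eliminates toward C5 or C7 instead of being substituted. Fallback: activation as a sulfonate and substitution by a cesium carboxylate. From 22, MsCl and Et3N (CH2Cl2, 0 °C) should give the 6β-methanesulfonate F5. This is displaced with inversion by cesium 4-(benzyloxy)-3-methoxybenzoate F6 (from acid 23 and Cs2CO3) with 18-crown-6 in toluene at 80 °C, and the sequence returns to the route at 24.

**Further compounds**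

F1 | step 8 | methyl 2-methoxy-1-methyl-2-(3,3-di-tert-butyl-6-methyl-1-isopropyl-2,4-dioxa-3-silabicyclo[3.2.1]oct-6-en-7-yl)cyclopropane-1-carboxylate (mixture of cyclopropane diastereomers) | COC(=O)C1(C)CC1(OC)C1=C(C)[C@H]2C[C@@]1(O[Si](C(C)(C)C)(C(C)(C)C)O2)C(C)C
F2 | step 8 | 2-methoxy-1-methyl-2-(3,3-di-tert-butyl-6-methyl-1-isopropyl-2,4-dioxa-3-silabicyclo[3.2.1]oct-6-en-7-yl)cyclopropane-1-carbaldehyde (mixture of cyclopropane diastereomers) | O=CC1(C)CC1(OC)C1=C(C)[C@H]2C[C@@]1(O[Si](C(C)(C)C)(C(C)(C)C)O2)C(C)C
F3 | step 9 | 5-bromo-2β,4β-(di-tert-butylsilylenedioxy)-6-(2-hydroxyethoxy)-6-methoxydauc-8-ene (mixture at C5 and C6) | COC1(OCCO)CC(C)=CC[C@@]2(C)[C@H]3C[C@@](O[Si](C(C)(C)C)(C(C)(C)C)O3)(C(C)C)C12Br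
F4 | step 9 | 2β,4β-(di-tert-butylsilylenedioxy)-6-(2-hydroxyethoxy)-6-methoxydauc-8-ene (H5 α, mixture at C6) | COC1(OCCO)CC(C)=CC[C@@]2(C)[C@H]3C[C@@](O[Si](C(C)(C)C)(C(C)(C)C)O3)(C(C)C)[C@H]12
F5 | step 16 | 2α-acetoxy-4β-hydroxydauc-8-en-6β-yl methanesulfonate | CS(=O)(=O)O[C@@H]1CC(C)=CC[C@@]2(C)[C@@H](OC(C)=O)C[C@@](O)(C(C)C)[C@H]12
F6 | step 16 | cesium 4-(benzyloxy)-3-methoxybenzoate | [Cs+].COc1cc(C([O-])=O)ccc1OCc1ccccc1
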